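(The data are simulated with constants of no real substance; noise was put on by code.)

- A flat line cannot tell you why a flask stopped: a balance that has been reached and a catalyst that has died both draw it. The flat stretch won't separate them, so you have to look at how the zeta flask got there.

in all of them: substrate 0.80 M; free catalyst 4.2 mM

|  | temperature | remark | time |
|---|---|---|---|
| zeta | 40 °C | the very flask that is asked about, followed so far |  |
| theta | 46 °C | run made earlier |  |
| flask | 40 °C |  | 8.0 d |

| run | time / h | target / % | substrate / % |
|---|---|---|---|
| zeta | 15.0 | 30.6 | 68.7 |
| zeta | 30.0 | 34.3 | 65.5 |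
| zeta | 60.0 | 35.9 | 63.8 |
| zeta | 96.0 | 36.5 | 63.7 |
| zeta | 192 | 35.6 | 63.8 |
| theta | 15.0 | 35.3 | 63.1 |
| theta | 30.0 | 36.5 | 61.9 |
| theta | 60.0 | 37.1 | 61.6 |
| theta | 96.0 | 36.6 | 61.9 |
| theta | 192 | 38.1 | 62.9 |

(each reading ± 0.5 percentage points)

- Tuesday's: at 8.0 d add free catalyst, 100% of the amount charged, then wait 15 d
- Friday's: at 8.0 d take out 90% of the target then present, then wait 15 d
- Monday's: change nothing and wait 15 d more
- Thursday's: at 8.0 d raise the temperature by 25 K, then wait 15 d

* target, in percent of the substrate first charged, at 8.0 d
* the remedy with the largest gain of target, or "none" below 2 percentage points (Tuesday's / Friday's / Monday's / Thursday's / none)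
* target present, with what was taken out counted in, in percent of the substrate first charged, after Tuesday's
* target present, with what was taken out counted in, in percent of the substrate first charged, after Monday's

- target that was removed still counts
- the analysis behind the earlier runs scatters by 0.5 percentage points, standard deviation
- additions bring no volume worth counting

- The zeta readings from 60.0 h on average 0.360 of the charge. Call this the charge yield: the fraction of the substrate present that one portion of catalyst turns into target before the flask stops.
- Take the gap, meaning the plateau minus the target. A first-order approach to a balance, with the catalyst working steadily, closes this gap by the same factor in equal times.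
- In the zeta readings the gap shrinks by a factor of 6.67 over the first 15.0 h, but by 3.18 over the next.
- Put the first factor back in and the gap at 30.0 h misses the reading by 0.89 percentage points, against a scatter of 0.5 points. The theta readings, with a plateau read at 0.373, miss the same way, by 0.66 points. That is a lean, not a proof, but I commit to it: the catalyst is dying (deactivation).
- My answers follow. Now stands at 0.360, and Monday's stays there. I book no gain for waiting, heating or taking out target: none of them adds catalyst.
- For Tuesday's, the first answer is a fresh portion repeating the yield, which totals 0.720. Go round again: that portion meets 0.640 of the charge, so it gains 0.230, and the total is 0.590. I pick Tuesday's.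
- The forecast parts from my reckoning on two answers: it gave 36.1% now, Friday's as best, 36.1% after Tuesday's and 36.1% after Monday's, saying “I favour equilibrium, but not overwhelmingly”.
- The flask gives 35.5% at 8.0 d, Tuesday's as best, 52.6% after Tuesday's and 35.5% after Monday's.

    substrate + free catalyst ⇌ catalyst intermediate A (K = 3.50 /M, k = 680 /M/h, Ea = 65.0 kJ/mol, ΔH = −3.00 kJ/mol)
    2 catalyst intermediate A → spent catalyst A (k = 450 /M/h, Ea = 45.0 kJ/mol)
    catalyst intermediate A ⇌ catalyst intermediate B (K = 1.80, k = 54.0 /h, Ea = 96.0 kJ/mol, ΔH = −55.0 kJ/mol)
    catalyst intermediate B ⇌ free catalyst + target (K = 0.340 M, k = 3500 /h, Ea = 68.0 kJ/mol, ΔH = −22.0 kJ/mol)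
    target + catalyst intermediate B → spent catalyst B (k = 0.980 /M/h, Ea = 78.0 kJ/mol)
    (constants at 40 °C)

- Up to 19.2 h in the flask, catalyst went round through catalyst intermediate A and catalyst intermediate B while target rose to 32.0%, and 91.7% of the catalyst charged ended as spent catalyst A. By 96.0 h free catalyst stood at 0%, with 7.84% as spent catalyst B and target at 35.5%. Tuesday's second portion, its gain taken over the substrate left, shows a charge yield of 0.267, lower than the 0.360 read for the first portion. In the neighbour flask charged with 0.20 M of substrate, target at 8.0 d gives a charge yield of 66.2%, higher than the 0.360 read in zeta.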